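## Remarks and numbering

Skeleton locants: C1 (CH2OH), C2 (with its CH3), C3, C4, C5, C6, O7, C8, C9 (with its CH3), C10, C11, C12 (OH, bonded back to C6). O13 is the lactone oxygen on C9 and C14 the lactone carbonyl on C6. C8 carries C15, C16, C17 (with its CH3), C18, C19 (CH2OH). In oxepane names O1 = O7, C2 = C6, C3 = C12, C6 = C9, C7 = C8. TBS = tert-butyldimethylsilyl, TES = triethylsilyl.

Assumption: the organocatalysts of steps 4, 12 and 14 are bought as reagents.

Compound numbers: 1 nerol; 2 its TBS ether; 3 epoxide; 4 aldehyde; 5 hexafluoroisopropyl acrylate; 6 Morita–Baylis–Hillman adduct; 7 its TES ether; 8 allylic alcohol; 9 allylic bromide; 10 methyl acetoacetate; 11 its dianion; 12 β-keto ester; 13 diazo keto ester; 14 diazo alcohol; 15 oxepanone; 16 acrolein; 17 keto aldehyde; 18 phosphonate; 19 its carbanion; 20 Z-enoate; 21 C12 carbinol; 22 its TBS ether; 23 diacid (key-step precursor); 24 iodolactone acid (key-step product); 25 mixed anhydride; 26 iodo alcohol; 27 methyl lactone; 28 target.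

## Analysis of the target

The target 28 is a C20 isoprenoid built on a 6,8-dioxabicyclo[3.2.2]nonan-7-one. Its oxepane (C6, O7, C8, C9, C10, C11, C12) is spanned between the 1,4-related carbons C6 and C9 by the lactone bridge C14(=O)–O13, which also defines a 1,4-dioxan-2-one ring (C6, C14, O13, C9, C8, O7) and a seven-membered lactone ring. There are four stereocentres, C6 (R), C8 (S), C9 (R) and C12 (S); C6 is fully substituted (carboxyl, ether oxygen, C5 chain, C12) and C9 is a tertiary alkyl-oxygen centre. The bridge puts C14 on C6 and O13 on C9 on one face of the oxepane, and the C12 hydroxyl lies on that face too. The C5 chain, the C15 chain and the C9 methyl lie on the other face, so the two chains are cis across the ring oxygen. Both chains end in Z-trisubstituted allylic alcohols: C17=C18 has the nerol pattern, and at C2=C3 the CH2OH group is cis to C4. Sensitive points are the allylic alcohols (ionisation, Z/E drift), the β-hydroxy lactone (retro-aldol, hydride reagents) and three alkenes that must survive every electrophilic and reductive step. The strategy rests on O13 sitting on tertiary C9 directly across the ring from the C14 carboxyl, so C9 can stay sp2 (C9=CH2) to the end and be made a stereocentre by carboxylate capture of the activated alkene. The same carboxyl is also δ,ε to the C2=C3 alkene of its own chain, so that alkene has to be switched off electronically while C9=CH2 is activated.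

## Retrosynthetic reasoning

28 back to 24. The last operation is desilylation of 27. The C9 methyl of 27 comes from the iodomethyl group of 26 by radical dehalogenation, and the C1 carbinol of 26 from the C1 carboxyl of 24 through the mixed anhydride 25. C1 is held at the acid level through the key step for two reasons: an alkene conjugated to a carboxylate does not compete for the electrophile, and a free acid can be reduced beside the lactone, which an ester could not.

24 back to 23 (key disconnection). The O13–C9 bond is cut. This is the only bond whose formation sets C9 without a separate stereocontrolled step, because the carboxyl on C6 can reach only one face of C9. It also avoids acylating a hindered tertiary alcohol. The forward reaction has to make the C14 carboxylate of 23 capture the C9=CH2 alkene across the oxepane at the tertiary carbon, and leave the other two alkenes alone.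

23 back to 20. Both methyl esters of 22 are hydrolysed together, the C12 oxygen of 21 is silylated, and the C12 carbinol comes from the ketone of 20 by reagent-controlled reduction. The ketone cannot be carried further, because the derived β-keto acid would decarboxylate.

20 back to 17 and 18. The C2=C3 bond is cut by a Z-selective phosphonate olefination. It installs the geometry in which C1 is cis to C4 and delivers C1 at the oxidation level wanted for the key step.

17 back to 15 and 16. The C5–C6 bond is cut. Conjugate addition of the β-keto ester 15 to acrolein 16 makes the quaternary centre with a very reactive electrophile and gives the three-carbon aldehyde arm directly. The forward step has to place the new chain cis to the C15 chain.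

15 back to 14. The O7–C6 bond is cut. In 15, C6 is flanked by two carbonyl groups, the substitution that stabilises a diazo precursor, so the ring closes by carbenoid O–H insertion. The other ether cut, O7–C8, would need displacement at a secondary allylic carbon.

14 back to 9 and 10. The C10–C11 bond is cut. The γ-carbon of the dianion 11 of methyl acetoacetate 10 brings in C11, C12, C6 and C14 at once. Diazo transfer (12 to 13) and removal of the TES group (13 to 14) follow.

9 back to 4 and 5. The C8–C9 bond is cut. An asymmetric Morita–Baylis–Hillman reaction of 4 with 5 creates C8 and the C9=CH2 unit in one step. Silylation (7), ester reduction (8) and bromination (9) turn the ester carbon into the electrophilic C10.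

4 back to 1. Nerol 1 supplies C15 to C19 with the Z alkene in place. Its distal alkene is cleaved through 2 and 3 to release C8 as the aldehyde.

## Alternatives that were turned down

Alternative 1: The C10=C11 bond is cut. A dioxanone diene A2, with a vinyl group on C9 and a vinyl-bearing silyloxy arm on C6, would be closed by second-generation Grubbs catalyst RuCl2(=CHPh)(PCy3)(H2IMes) to the bridged alkene A1. In its favour, metathesis of two monosubstituted vinyl groups is more predictable than a transannular electrophilic closure, and with truncated side arms there is no competition among alkenes. Against it, A2 must already hold the quaternary C6 and the tertiary C9 (methyl, vinyl, oxygen) in a 1,4-cis relation on a six-membered lactone, so the hardest stereochemical problem is moved in front of the key step. The ring alkene then has to be hydrogenated, which is why the arms are truncated. Both Z-trisubstituted alkenes must afterwards be built on a molecule that contains the lactone, and reducing a Z-enoate there to the allylic alcohol is not chemoselective. The chosen route is weaker on the certainty of the ring closure, but it takes one Z alkene intact from nerol, creates C9 in the key step and needs three steps after it.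

Alternative 2: The O7–C8 bond is cut through a ketal. A C8 keto C6,C12-diol would be closed by acid to the bicyclic ketal A4, and i-Bu2AlH would cleave the C12-oxygen to C8 bond with hydride delivery to C8, giving oxepane A3. In its favour, C8 is set on a rigid template and the C6/C12 diol can come from an asymmetric dihydroxylation. On the C6/C8 relation this is stronger than the conjugate addition of the chosen route. Against it, A4 is a 6,8-dioxabicyclo[3.2.1]octane, and aluminium hydrides usually open this system so that the six-membered ether survives, which would give a tetrahydropyran instead of the oxepane. The tertiary C9 carbinol must also be set acyclically next to the C8 ketone. After A3, C14 still has to be oxidised from a protected alcohol to the acid and joined to the hindered tertiary C9 hydroxyl to close a bridged lactone. The chosen route makes O13–C9 by alkene activation, where the tertiary character of C9 helps, and needs no oxidation at C14.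

Alternative 3: The C6–C12 bond is cut. SmI2 would reduce the C6–Br bond of the bromo dioxanone aldehyde A6 to a samarium enolate that adds to the tethered C12 aldehyde, giving the bis-silyl ether A5, one deprotection from the target. In its favour, this is the most convergent plan, the bridge enforces the C6 configuration, and SmI2 tolerates alkenes and silyl ethers. On the step count after the key step it is stronger than the chosen route. Against it, A6 is an α-bromo-α-alkoxy lactone at a fully substituted carbon. It should ionise like a glycosyl bromide and would be hard to make beside three alkenes and an aldehyde. The C12 configuration depends on the aldehyde orientation in a bridged transition state that offers little basis for prediction, and C8 and C9 must still be set beforehand. The chosen route keeps every intermediate stable and sets C12 by reagent control on a monocyclic ketone.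

Key step: step 17

## Route

Step 1
Reactants: 1 nerol
Product: 2 tert-butyl{[(2Z)-3,7-dimethylocta-2,6-dien-1-yl]oxy}dimethylsilane
Conditions: TBSCl, imidazole, CH2Cl2, 0 °C to rt
Reagents that add atoms: tert-butyldimethylsilyl chloride, CC(C)(C)[Si](C)(C)Cl
Why: Standard silylation of a primary allylic alcohol; the ether is kept to the end and lowers the nucleophilicity of the C17=C18 alkene.

Step 2
Reactants: 2 nerol TBS ether
Product: 3 tert-butyl{[(2Z)-5-(3,3-dimethyloxiran-2-yl)-3-methylpent-2-en-1-yl]oxy}dimethylsilane (racemic at the epoxide carbon)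
Conditions: mCPBA (1 equiv), NaHCO3, CH2Cl2, –20 to 0 °C
Reagents that add atoms: 3-chloroperoxybenzoic acid, OOC(=O)c1cccc(Cl)c1
Why: Prilezhaev epoxidation; the distal alkene is the more electron-rich one because the C17=C18 alkene is deactivated by the allylic silyloxy group, so one equivalent of peracid should react there (the new stereocentre is destroyed in step 3).

Step 3
Reactants: 3 epoxide
Product: 4 (4Z)-6-[(tert-butyldimethylsilyl)oxy]-4-methylhex-4-enal
Conditions: H5IO6, THF–H2O, 0 °C
Reagents that add atoms: none
Why: Acid-mediated hydration of the epoxide and periodate glycol cleavage in one flask; C8 is released as the aldehyde and the Z alkene is untouched.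

Step 4
Reactants: 4 aldehyde; 5 1,1,1,3,3,3-hexafluoropropan-2-yl prop-2-enoate
Product: 6 1,1,1,3,3,3-hexafluoropropan-2-yl (3S,6Z)-8-[(tert-butyldimethylsilyl)oxy]-3-hydroxy-6-methyl-2-methylideneoct-6-enoate
Conditions: α-isocupreine (C19H22N2O2, 10 mol%), DMF, –55 °C
Reagents that add atoms: none
Why: Morita–Baylis–Hillman reaction in its cinchona-catalysed asymmetric form: the quinuclidine nitrogen adds to the activated acrylate and the phenolic OH organises the aldol-type addition; β-isocupreidine gives the R series, and its quinine-derived pseudoenantiomer α-isocupreine is chosen because it should give the S carbinol at C8.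

Step 5
Reactants: 6 adduct
Product: 7 1,1,1,3,3,3-hexafluoropropan-2-yl (3S,6Z)-8-[(tert-butyldimethylsilyl)oxy]-6-methyl-2-methylidene-3-[(triethylsilyl)oxy]oct-6-enoate
Conditions: TESOTf, 2,6-lutidine, CH2Cl2, –78 °C
Reagents that add atoms: triethylsilyl trifluoromethanesulfonate, CC[Si](CC)(CC)OS(=O)(=O)C(F)(F)F
Why: A silyl triflate with a hindered pyridine silylates the carbinol without a nucleophile that could attack the activated ester; TES is chosen so that it can later be removed beside the primary TBS ether.

Step 6
Reactants: 7 silyl ether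
Product: 8 (3S,6Z)-8-[(tert-butyldimethylsilyl)oxy]-6-methyl-2-methylidene-3-[(triethylsilyl)oxy]oct-6-en-1-ol
Conditions: i-Bu2AlH, CH2Cl2, –78 °C; aq. KNaC4H4O6
Reagents that add atoms: none
Why: 1,2-Reduction of an α-substituted acrylate ester to the allylic alcohol by an aluminium hydride; the silyl ethers are inert and C10 is now at the alcohol level.

Step 7
Reactants: 8 allylic alcohol
Product: 9 (3S,6Z)-2-(bromomethyl)-8-[(tert-butyldimethylsilyl)oxy]-6-methyl-3-[(triethylsilyl)oxy]octa-1,6-diene
Conditions: CBr4, PPh3, 2,6-lutidine, CH2Cl2, 0 °C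
Reagents that add atoms: tetrabromomethane, BrC(Br)(Br)Br
Why: Appel bromination of a primary allylic alcohol under buffered conditions; direct and allylic displacement lead to the same 2-substituted allyl bromide.

Step 8
Reactants: 9 allylic bromide; 10 methyl acetoacetate
Product: 12 methyl (7S,10Z)-12-[(tert-butyldimethylsilyl)oxy]-10-methyl-6-methylidene-3-oxo-7-[(triethylsilyl)oxy]dodec-10-enoate, via methyl acetoacetate dianion 11 (not isolated)
Conditions: 10, NaH then n-BuLi, THF, 0 °C; then 9, 0 °C; aq. NH4Cl
Reagents that add atoms: none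
Why: Weiler dianion alkylation: the γ-carbanion is the more nucleophilic site and displaces the allylic bromide (both displacement modes converge), forming C10–C11 and bringing in C11, C12, C6 and C14.

Step 9
Reactants: 12 β-keto ester
Product: 13 methyl (7S,10Z)-12-[(tert-butyldimethylsilyl)oxy]-2-diazo-10-methyl-6-methylidene-3-oxo-7-[(triethylsilyl)oxy]dodec-10-enoate
Conditions: p-ABSA, Et3N, MeCN, 0 °C to rt
Reagents that add atoms: 4-acetamidobenzenesulfonyl azide, CC(=O)Nc1ccc(cc1)S(=O)(=O)N=[N+]=[N-]
Why: Regitz diazo transfer to the activated methylene C6; the silyl ether keeps the C8 oxygen from forming a hemiketal with the C12 ketone until that ketone is tied up in the diazo dicarbonyl unit.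

Step 10
Reactants: 13 diazo keto ester
Product: 14 methyl (7S,10Z)-12-[(tert-butyldimethylsilyl)oxy]-2-diazo-7-hydroxy-10-methyl-6-methylidene-3-oxododec-10-enoate
Conditions: PPTS (cat.), MeOH–CH2Cl2, 0 °C
Reagents that add atoms: none
Why: Mild acidic methanolysis cleaves the secondary TES ether much faster than the primary TBS ether, and the acceptor-substituted diazo group tolerates the weak acid.

Step 11
Reactants: 14 diazo alcohol
Product: 15 methyl (7S)-7-{(3Z)-5-[(tert-butyldimethylsilyl)oxy]-3-methylpent-3-en-1-yl}-6-methylidene-3-oxooxepane-2-carboxylate (C2 epimers and enol)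
Conditions: Rh2(OAc)4 (1 mol%), benzene, 80 °C, slow addition, 0.01 M
Reagents that add atoms: none
Why: Intramolecular rhodium-carbenoid O–H insertion, a known route to 3-oxooxepane-2-carboxylates from δ-hydroxy α-diazo β-keto esters: the hydroxyl oxygen attacks the carbenoid at C6 and proton transfer gives the O7–C6 ether; O–H insertion is expected to outrun cyclopropanation of C9=CH2, and the C6 configuration formed here is irrelevant.

Step 12
Reactants: 15 oxepanone; 16 acrolein
Product: 17 methyl (2R,7S)-7-{(3Z)-5-[(tert-butyldimethylsilyl)oxy]-3-methylpent-3-en-1-yl}-6-methylidene-3-oxo-2-(3-oxopropyl)oxepane-2-carboxylate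
Conditions: 16 (3 equiv), 9-O-benzylcupreidine or 9-O-benzylcupreine (C26H28N2O2, 10 mol%, the matched pseudoenantiomer), CH2Cl2, –25 °C
Reagents that add atoms: none
Why: Amine-catalysed Michael addition of a cyclic β-keto ester to acrolein, known in enantioselective form with 6'-hydroxy cinchona catalysts (quinuclidine deprotonates C6, the phenol activates acrolein). The quaternary centre is set by the face of the planar enol: attack anti to the pseudoaxial C8–H puts the new chain cis to the C15 chain, and the catalyst pseudoenantiomer is chosen to reinforce that face.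

Step 13
Reactants: 17 keto aldehyde; 18 methyl 2-[bis(2,2,2-trifluoroethoxy)phosphoryl]propanoate
Product: 20 methyl (2R,7S)-7-{(3Z)-5-[(tert-butyldimethylsilyl)oxy]-3-methylpent-3-en-1-yl}-2-[(3Z)-5-methoxy-4-methyl-5-oxopent-3-en-1-yl]-6-methylidene-3-oxooxepane-2-carboxylate, via phosphonate carbanion 19 (not isolated)
Conditions: 18, KN(SiMe3)2, 18-crown-6, THF, –78 °C; then 17
Reagents that add atoms: none
Why: Still–Gennari olefination: the electron-poor phosphonate eliminates under kinetic control to the Z-2-methyl enoate, with C1 cis to C4; the aldehyde reacts far faster than the hindered C12 ketone.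

Step 14
Reactants: 20 keto diester
Product: 21 methyl (2R,3S,7S)-7-{(3Z)-5-[(tert-butyldimethylsilyl)oxy]-3-methylpent-3-en-1-yl}-3-hydroxy-2-[(3Z)-5-methoxy-4-methyl-5-oxopent-3-en-1-yl]-6-methylideneoxepane-2-carboxylate
Conditions: (R)-2-methyl-CBS-oxazaborolidine (C18H20BNO, 0.5 equiv), catecholborane, toluene, –78 to –40 °C
Reagents that add atoms: none
Why: Corey–Bakshi–Shibata reduction: the ketone lies between the fully substituted C6 (large) and the ring CH2 C11 (small), so the R catalyst should give the 12S carbinol with OH cis to the C14 ester; catecholborane neither hydroborates the alkenes nor reduces the esters at this temperature.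

Step 15
Reactants: 21 carbinol
Product: 22 methyl (2R,3S,7S)-3-[(tert-butyldimethylsilyl)oxy]-7-{(3Z)-5-[(tert-butyldimethylsilyl)oxy]-3-methylpent-3-en-1-yl}-2-[(3Z)-5-methoxy-4-methyl-5-oxopent-3-en-1-yl]-6-methylideneoxepane-2-carboxylate
Conditions: TBSOTf, 2,6-lutidine, CH2Cl2, 0 °C to rt
Reagents that add atoms: tert-butyldimethylsilyl trifluoromethanesulfonate, CC(C)(C)[Si](C)(C)OS(=O)(=O)C(F)(F)F
Why: The silyl triflate is needed for the hindered secondary alcohol; the ether blocks retro-aldol cleavage in step 16 and participation of this oxygen in step 17.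

Step 16
Reactants: 22 diester
Product: 23 (2R,3S,7S)-3-[(tert-butyldimethylsilyl)oxy]-7-{(3Z)-5-[(tert-butyldimethylsilyl)oxy]-3-methylpent-3-en-1-yl}-2-[(3Z)-4-carboxypent-3-en-1-yl]-6-methylideneoxepane-2-carboxylic acid
Conditions: LiOH, THF–MeOH–H2O, 45 °C; then 1 M HCl to pH 4, 0 °C
Reagents that add atoms: lithium hydroxide, [Li+].[OH-]
Why: Saponification of both methyl esters; the α-alkoxy ester on C6 is inductively activated despite its substitution, and no retro-aldol or β-elimination is open because C12–O is silylated and C6 bears no hydrogen.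

Step 17
Reactants: 23 diacid
Product: 24 (2Z)-5-[(1R,2S,5R,9S)-2-[(tert-butyldimethylsilyl)oxy]-9-{(3Z)-5-[(tert-butyldimethylsilyl)oxy]-3-methylpent-3-en-1-yl}-5-(iodomethyl)-7-oxo-6,8-dioxabicyclo[3.2.2]nonan-1-yl]-2-methylpent-2-enoic acid
Conditions: I2 (2.5 equiv), NaHCO3, MeCN–H2O, 0 °C, dark; aq. Na2S2O3; pH 4
Reagents that add atoms: iodine, II
Why: Electrophilic iodine adds reversibly to the alkenes, and the iodonium at C9=CH2 is opened at its tertiary carbon by the C14 carboxylate held on the same ring; this is an iodolactonisation of the δ,ε-unsaturated-acid type run across the oxepane. The new O13–C9 bond closes the 1,4-dioxan-2-one ring (C6, C14, O13, C9, C8, O7) in a 6-exo-trig mode, and the same bond completes the seven-membered lactone ring through C12–C11–C10, again with the alkene exocyclic. C9 is the only new stereocentre and is set by C6: the carboxylate can reach only the face of C9 that is syn to C14, which leaves CH2I on the face where the C5 and C15 chains already sit. Attack at the tertiary carbon is secured by the 1,1-disubstitution of the alkene and by the short tether, which cannot reach the CH2 terminus. Chemoselectivity is built into the substrate: the C2=C3 alkene, also δ,ε to this carboxyl, is conjugated with the C1 carboxylate and should not take up iodine, and the C17=C18 alkene has no carboxylate within reach of a normal ring, so its iodonium reverts. The C12 oxygen is on the carboxyl face and could close a five-membered ether onto C9; the TBS group and the anionic carboxylate are relied on to make lactonisation the faster capture. The C5 chain lies pseudoequatorial in the boat-like conformer that brings the pseudoaxial carboxylate over C9.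

Step 18
Reactants: 24 iodolactone acid
Product: 26 (1R,2S,5R,9S)-2-[(tert-butyldimethylsilyl)oxy]-9-{(3Z)-5-[(tert-butyldimethylsilyl)oxy]-3-methylpent-3-en-1-yl}-1-[(3Z)-5-hydroxy-4-methylpent-3-en-1-yl]-5-(iodomethyl)-6,8-dioxabicyclo[3.2.2]nonan-7-one, via mixed carbonic anhydride 25 (not isolated)
Conditions: i-BuOCOCl, N-methylmorpholine, THF, –15 °C; then NaBH4, MeOH, –15 to 0 °C
Reagents that add atoms: none
Why: Mixed-anhydride activation and borohydride reduction turns a carboxylic acid into the primary alcohol under conditions that leave a lactone, a primary iodide and silyl ethers alone; only the C1 acid is free, and 1,2-reduction of the α-methyl enoyl unit should keep the Z geometry.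

Step 19
Reactants: 26 iodo alcohol
Product: 27 (1R,2S,5R,9S)-2-[(tert-butyldimethylsilyl)oxy]-9-{(3Z)-5-[(tert-butyldimethylsilyl)oxy]-3-methylpent-3-en-1-yl}-1-[(3Z)-5-hydroxy-4-methylpent-3-en-1-yl]-5-methyl-6,8-dioxabicyclo[3.2.2]nonan-7-one
Conditions: Bu3SnH (0.3 M), AIBN, benzene, 80 °C
Reagents that add atoms: none
Why: Radical chain dehalogenation; the stannane concentration is kept high so that hydrogen transfer to the primary radical outpaces the 1,2-acyloxy shift open to a β-(acyloxy)alkyl radical, and C9 is not touched.

Step 20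
Reactants: 27 bis-silyl ether
Product: 28 (1R,2S,5R,9S)-2-hydroxy-1-[(3Z)-5-hydroxy-4-methylpent-3-en-1-yl]-9-[(3Z)-5-hydroxy-3-methylpent-3-en-1-yl]-5-methyl-6,8-dioxabicyclo[3.2.2]nonan-7-one (CNP0105745.1)
Conditions: HF·pyridine, pyridine, THF, 0 °C to rt
Reagents that add atoms: none
Why: Buffered fluoride cleaves the primary allylic and the hindered secondary TBS ether; the medium is neither basic enough for retro-aldol or lactone opening nor acidic enough to ionise the allylic alcohols.

## Compound list

1 | nerol, (2Z)-3,7-dimethylocta-2,6-dien-1-ol | CC(C)=CCC/C(C)=C\CO | starting material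
2 | nerol TBS ether | CC(C)=CCC/C(C)=C\CO[Si](C)(C)C(C)(C)C | intermediate
3 | 6,7-epoxide of 2 (racemic epoxide carbon) | CC1(C)OC1CC/C(C)=C\CO[Si](C)(C)C(C)(C)C | intermediate
4 | (4Z)-6-(TBS-oxy)-4-methylhex-4-enal | O=CCC/C(C)=C\CO[Si](C)(C)C(C)(C)C | intermediate
5 | 1,1,1,3,3,3-hexafluoropropan-2-yl prop-2-enoate | C=CC(=O)OC(C(F)(F)F)C(F)(F)F | starting material
6 | hexafluoroisopropyl (3S,6Z)-8-(TBS-oxy)-3-hydroxy-6-methyl-2-methylideneoct-6-enoate | C=C(C(=O)OC(C(F)(F)F)C(F)(F)F)[C@@H](O)CC/C(C)=C\CO[Si](C)(C)C(C)(C)C | intermediate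
7 | TES ether of 6 | C=C(C(=O)OC(C(F)(F)F)C(F)(F)F)[C@@H](O[Si](CC)(CC)CC)CC/C(C)=C\CO[Si](C)(C)C(C)(C)C | intermediate
8 | (3S,6Z)-8-(TBS-oxy)-6-methyl-2-methylidene-3-(TES-oxy)oct-6-en-1-ol | C=C(CO)[C@@H](O[Si](CC)(CC)CC)CC/C(C)=C\CO[Si](C)(C)C(C)(C)C | intermediate
9 | (3S,6Z)-2-(bromomethyl)-8-(TBS-oxy)-6-methyl-3-(TES-oxy)octa-1,6-diene | C=C(CBr)[C@@H](O[Si](CC)(CC)CC)CC/C(C)=C\CO[Si](C)(C)C(C)(C)C | intermediate
10 | methyl acetoacetate (methyl 3-oxobutanoate) | CC(=O)CC(=O)OC | starting material
11 | sodium lithium dianion of methyl acetoacetate, formed in the flask | [Na+].[Li+].[CH2-]C(=O)[CH-]C(=O)OC | intermediate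
12 | methyl (7S,10Z)-12-(TBS-oxy)-10-methyl-6-methylidene-3-oxo-7-(TES-oxy)dodec-10-enoate | COC(=O)CC(=O)CCC(=C)[C@@H](O[Si](CC)(CC)CC)CC/C(C)=C\CO[Si](C)(C)C(C)(C)C | intermediate
13 | 2-diazo derivative of 12 | COC(=O)C(=[N+]=[N-])C(=O)CCC(=C)[C@@H](O[Si](CC)(CC)CC)CC/C(C)=C\CO[Si](C)(C)C(C)(C)C | intermediate
14 | methyl (7S,10Z)-12-(TBS-oxy)-2-diazo-7-hydroxy-10-methyl-6-methylidene-3-oxododec-10-enoate | COC(=O)C(=[N+]=[N-])C(=O)CCC(=C)[C@@H](O)CC/C(C)=C\CO[Si](C)(C)C(C)(C)C | intermediate
15 | methyl (7S)-7-[(3Z)-5-(TBS-oxy)-3-methylpent-3-en-1-yl]-6-methylidene-3-oxooxepane-2-carboxylate (C2 epimers) | COC(=O)C1O[C@@H](CC/C(C)=C\CO[Si](C)(C)C(C)(C)C)C(=C)CCC1=O | intermediate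
16 | acrolein (prop-2-enal) | C=CC=O | starting material
17 | methyl (2R,7S)-7-[(3Z)-5-(TBS-oxy)-3-methylpent-3-en-1-yl]-6-methylidene-3-oxo-2-(3-oxopropyl)oxepane-2-carboxylate | O=CCC[C@@]1(C(=O)OC)O[C@@H](CC/C(C)=C\CO[Si](C)(C)C(C)(C)C)C(=C)CCC1=O | intermediate
18 | methyl 2-[bis(2,2,2-trifluoroethoxy)phosphoryl]propanoate | COC(=O)C(C)P(=O)(OCC(F)(F)F)OCC(F)(F)F | starting material
19 | potassium carbanion of 18, formed in the flask | [K+].COC(=O)[C-](C)P(=O)(OCC(F)(F)F)OCC(F)(F)F | intermediate
20 | methyl (2R,7S)-7-[(3Z)-5-(TBS-oxy)-3-methylpent-3-en-1-yl]-2-[(3Z)-5-methoxy-4-methyl-5-oxopent-3-en-1-yl]-6-methylidene-3-oxooxepane-2-carboxylate | C/C(=C/CC[C@@]1(C(=O)OC)O[C@@H](CC/C(C)=C\CO[Si](C)(C)C(C)(C)C)C(=C)CCC1=O)C(=O)OC | intermediate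
21 | (2R,3S,7S)-3-hydroxy diester from 20 | C/C(=C/CC[C@@]1(C(=O)OC)O[C@@H](CC/C(C)=C\CO[Si](C)(C)C(C)(C)C)C(=C)CC[C@@H]1O)C(=O)OC | intermediate
22 | (2R,3S,7S)-3-(TBS-oxy) diester | C/C(=C/CC[C@@]1(C(=O)OC)O[C@@H](CC/C(C)=C\CO[Si](C)(C)C(C)(C)C)C(=C)CC[C@@H]1O[Si](C)(C)C(C)(C)C)C(=O)OC | intermediate
23 | (2R,3S,7S)-3-(TBS-oxy)-7-[(3Z)-5-(TBS-oxy)-3-methylpent-3-en-1-yl]-2-[(3Z)-4-carboxypent-3-en-1-yl]-6-methylideneoxepane-2-carboxylic acid | C/C(=C/CC[C@@]1(C(=O)O)O[C@@H](CC/C(C)=C\CO[Si](C)(C)C(C)(C)C)C(=C)CC[C@@H]1O[Si](C)(C)C(C)(C)C)C(=O)O | intermediate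
24 | (1R,2S,5R,9S)-5-(iodomethyl) bicyclic lactone with C1 carboxylic acid | C/C(=C/CC[C@@]12O[C@@H](CC/C(C)=C\CO[Si](C)(C)C(C)(C)C)[C@@](CI)(CC[C@@H]1O[Si](C)(C)C(C)(C)C)OC2=O)C(=O)O | intermediate
25 | isobutyl carbonic mixed anhydride of 24, formed in the flask | C/C(=C/CC[C@@]12O[C@@H](CC/C(C)=C\CO[Si](C)(C)C(C)(C)C)[C@@](CI)(CC[C@@H]1O[Si](C)(C)C(C)(C)C)OC2=O)C(=O)OC(=O)OCC(C)C | intermediate
26 | (1R,2S,5R,9S)-5-(iodomethyl) bicyclic lactone with C1 allylic alcohol | C/C(=C/CC[C@@]12O[C@@H](CC/C(C)=C\CO[Si](C)(C)C(C)(C)C)[C@@](CI)(CC[C@@H]1O[Si](C)(C)C(C)(C)C)OC2=O)CO | intermediate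
27 | (1R,2S,5R,9S)-5-methyl bicyclic lactone, TBS at C12–O and C19–O | C/C(=C/CC[C@@]12O[C@@H](CC/C(C)=C\CO[Si](C)(C)C(C)(C)C)[C@@](C)(CC[C@@H]1O[Si](C)(C)C(C)(C)C)OC2=O)CO | intermediate
28 | CNP0105745.1, (1R,2S,5R,9S)-2-hydroxy-1-[(3Z)-5-hydroxy-4-methylpent-3-en-1-yl]-9-[(3Z)-5-hydroxy-3-methylpent-3-en-1-yl]-5-methyl-6,8-dioxabicyclo[3.2.2]nonan-7-one | C/C(=C/CC[C@@]12O[C@@H](CC/C(C)=C\CO)[C@@](C)(CC[C@@H]1O)OC2=O)CO | target

## Step count and least certain steps

Total: 20 steps. Longest linear sequence: 20 steps (1 to 28); compounds 5, 10, 16 and 18 are bought and enter directly.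

Step 17 (key step). The likeliest failure is slow transannular capture, because the oxepane must adopt a boat-like conformer with the carboxylate pseudoaxial. Slower processes could then take over: iodohydrin formation at the electron-rich C17=C18 alkene, or attack of the C12 silyloxy oxygen on C9 with loss of the silyl group. The fallback changes the mode of alkene activation. Starting from 23, a cobalt-hydride hydrogen-atom transfer would be run with the Co(salen) complex C36H52CoN2O2 (divalent cobalt), N-fluoro-2,4,6-trimethylpyridinium triflate and PhSiH3. It puts hydrogen on the CH2 terminus and lets the carboxylate trap the oxidised tertiary centre, giving the methyl lactone acid F1 directly. Its C1 carboxyl is then reduced through the mixed anhydride F2 with NaBH4, and the route is rejoined at 27 without the tin step.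

Step 12. The likeliest failure is poor facial selectivity at C6. The bias of the ring across O7 is small, and the control by the cinchona catalyst is extrapolated from carbocyclic β-keto esters. Aldol closure of the keto aldehyde is a second risk. The fallback starts from 15. A palladium-catalysed asymmetric allylic alkylation (Pd2(dba)3·CHCl3 as zerovalent palladium source, the matching enantiomer of the DACH-phenyl Trost ligand, allyl acetate, tetramethylguanidine) gives the 2-allyl keto ester F3. Hydroboration with RhCl(PPh3)3 and catecholborane, selective for the monosubstituted alkene, followed by NaBO3 oxidation, gives the primary alcohol F4. Dess–Martin oxidation returns the route at 17.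

Step 11. The likeliest failure is diversion of the carbenoid into cyclopropanation of the nearby C9=CH2 alkene, which would close a five-membered ring, or into an allylic shift of the oxonium ylide. The fallback avoids carbenoids and starts from 9. Alkylation of the lithium enolate of N-methoxy-N-methylacetamide (LiN(i-Pr)2, –78 °C) gives the amide F5. Methanolysis of the TES ether gives the hydroxy amide F6, and O-alkylation with NaH and methyl bromoacetate gives the glycolate ether F7. LiN(SiMe3)2 then closes the ring by Dieckmann-type acylation of the ester enolate on the Weinreb amide, returning the route at 15.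

Step 4. The likeliest failure is low conversion and eroded enantiomeric purity, since amine-catalysed additions to an enolisable aliphatic aldehyde compete with aldol and acetal side reactions. The fallback starts from 4 and sets C8 by reduction. The bromide F8 (from 2,3-dibromopropene and 4-methoxybenzyl alcohol) is lithiated with t-BuLi and added to 4 to give the racemic carbinol F9. Dess–Martin oxidation gives the enone F10, and (R)-2-methyl-CBS-oxazaborolidine with catecholborane gives the S carbinol F11. TESOTf gives F12, and DDQ removes the 4-methoxybenzyl group to return the route at 8.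

Step 14. The likeliest failure is slow reduction of the hindered ketone, so that uncatalysed hydride transfer erodes the selectivity at C12. The fallback is biocatalytic: 20 would be screened against ketoreductases with cofactor recycling, a class of enzymes that reduces 2,2-disubstituted cyclic β-keto esters to the S carbinols, returning the route at 21 without new intermediates.

## Further compounds

F1 | step 17 | (1R,2S,5R,9S)-5-methyl bicyclic lactone with C1 carboxylic acid, TBS at C12–O and C19–O | C/C(=C/CC[C@@]12O[C@@H](CC/C(C)=C\CO[Si](C)(C)C(C)(C)C)[C@@](C)(CC[C@@H]1O[Si](C)(C)C(C)(C)C)OC2=O)C(=O)O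
F2 | step 17 | isobutyl carbonic mixed anhydride of F1 | C/C(=C/CC[C@@]12O[C@@H](CC/C(C)=C\CO[Si](C)(C)C(C)(C)C)[C@@](C)(CC[C@@H]1O[Si](C)(C)C(C)(C)C)OC2=O)C(=O)OC(=O)OCC(C)C
F3 | step 12 | methyl (2R,7S)-2-allyl-7-[(3Z)-5-(TBS-oxy)-3-methylpent-3-en-1-yl]-6-methylidene-3-oxooxepane-2-carboxylate | C=CC[C@@]1(C(=O)OC)O[C@@H](CC/C(C)=C\CO[Si](C)(C)C(C)(C)C)C(=C)CCC1=O
F4 | step 12 | methyl (2R,7S)-2-(3-hydroxypropyl)-7-[(3Z)-5-(TBS-oxy)-3-methylpent-3-en-1-yl]-6-methylidene-3-oxooxepane-2-carboxylate | OCCC[C@@]1(C(=O)OC)O[C@@H](CC/C(C)=C\CO[Si](C)(C)C(C)(C)C)C(=C)CCC1=O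
F5 | step 11 | (5S,8Z)-10-(TBS-oxy)-N-methoxy-N,8-dimethyl-4-methylidene-5-(TES-oxy)dec-8-enamide | CON(C)C(=O)CCC(=C)[C@@H](O[Si](CC)(CC)CC)CC/C(C)=C\CO[Si](C)(C)C(C)(C)C
F6 | step 11 | (5S,8Z)-10-(TBS-oxy)-5-hydroxy-N-methoxy-N,8-dimethyl-4-methylidenedec-8-enamide | CON(C)C(=O)CCC(=C)[C@@H](O)CC/C(C)=C\CO[Si](C)(C)C(C)(C)C
F7 | step 11 | methyl 2-{[(5S,8Z)-10-(TBS-oxy)-1-[methoxy(methyl)amino]-8-methyl-4-methylidene-1-oxodec-8-en-5-yl]oxy}acetate | CON(C)C(=O)CCC(=C)[C@@H](OCC(=O)OC)CC/C(C)=C\CO[Si](C)(C)C(C)(C)C
F8 | step 4 | 1-{[(2-bromoprop-2-en-1-yl)oxy]methyl}-4-methoxybenzene | C=C(Br)COCc1ccc(OC)cc1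
F9 | step 4 | racemic (6Z)-8-(TBS-oxy)-2-{[(4-methoxybenzyl)oxy]methyl}-6-methylocta-1,6-dien-3-ol | C=C(COCc1ccc(OC)cc1)C(O)CC/C(C)=C\CO[Si](C)(C)C(C)(C)C
F10 | step 4 | (6Z)-8-(TBS-oxy)-2-{[(4-methoxybenzyl)oxy]methyl}-6-methylocta-1,6-dien-3-one | C=C(COCc1ccc(OC)cc1)C(=O)CC/C(C)=C\CO[Si](C)(C)C(C)(C)C
F11 | step 4 | (3S,6Z)-8-(TBS-oxy)-2-{[(4-methoxybenzyl)oxy]methyl}-6-methylocta-1,6-dien-3-ol | C=C(COCc1ccc(OC)cc1)[C@@H](O)CC/C(C)=C\CO[Si](C)(C)C(C)(C)C
F12 | step 4 | TES ether of F11 | C=C(COCc1ccc(OC)cc1)[C@@H](O[Si](CC)(CC)CC)CC/C(C)=C\CO[Si](C)(C)C(C)(C)C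
F0 | step 14 | none | none
A1 | alternative 1 | bridged lactone with C10=C11, C12–OTBS, 2-(tert-butyldiphenylsilyloxy)ethyl on C6 and 2-(4-methoxybenzyloxy)ethyl on C8 | CC(C)(C)[Si](c1ccccc1)(c1ccccc1)OCC[C@@]12O[C@@H](CCOCc3ccc(OC)cc3)[C@@](C)(C=C[C@@H]1O[Si](C)(C)C(C)(C)C)OC2=O
A2 | alternative 1 | 1,4-dioxan-2-one diene with vinyl and methyl on C9 and a 1-(TBS-oxy)allyl arm on C6, configured as in A1 | CC(C)(C)[Si](c1ccccc1)(c1ccccc1)OCC[C@]1([C@@H](O[Si](C)(C)C(C)(C)C)C=C)O[C@@H](CCOCc2ccc(OC)cc2)[C@@](C)(C=C)OC1=O
A3 | alternative 2 | oxepane with C8–H set, free C12 hydroxyl, C9–OTES and C14 as 4-methoxybenzyl ether | C/C(=C/CC[C@@]1(COCc2ccc(OC)cc2)O[C@@H](CC/C(C)=C\CO[Si](C)(C)C(C)(C)C)[C@@](C)(CC[C@@H]1O)O[Si](CC)(CC)CC)CO[Si](C)(C)C(C)(C)C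
A4 | alternative 2 | 6,8-dioxabicyclo[3.2.1]octane ketal at C8 bridging the C6 and C12 oxygens | C/C(=C/CC[C@@]1(COCc2ccc(OC)cc2)O[C@]3(CC/C(C)=C\CO[Si](C)(C)C(C)(C)C)O[C@H]1CC[C@@]3(C)O[Si](CC)(CC)CC)CO[Si](C)(C)C(C)(C)C
A5 | alternative 3 | bis-TBS ether of the target at C1–O and C19–O with free C12 hydroxyl | C/C(=C/CC[C@@]12O[C@@H](CC/C(C)=C\CO[Si](C)(C)C(C)(C)C)[C@@](C)(CC[C@@H]1O)OC2=O)CO[Si](C)(C)C(C)(C)C
A6 | alternative 3 | 3-bromo-1,4-dioxan-2-one with the C5 chain on the brominated C6 (either configuration) and a 3-oxopropyl arm on C9 | C/C(=C/CCC1(Br)O[C@@H](CC/C(C)=C\CO[Si](C)(C)C(C)(C)C)[C@@](C)(CCC=O)OC1=O)CO[Si](C)(C)C(C)(C)C
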